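**Assumption:** labdane-half carbons are primed (C12′ etc.), the quinoid half uses abietane numbering, and the (R)-dichloro-BINOL·SbCl5 promoter is taken to give the natural (5S,10S) series (use the (S)-ligand if the sense is opposite).

## Retrosynthetic overview

1. Last step: intermolecular perezone-type [5+2] of the free hydroxyquinone aldehyde 13 (C8–C9–C11–C12–C13 as the five-carbon unit, C14=O as bridge) with the terminal vinyl C14′=C15′ of the free acid 21. It forms the bicyclo[3.2.1]octane and sets C8, C13 and C14′ at once, without protecting groups.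
2. 13 ⇐ arene-to-hydroxyquinone oxidation of 8 ⇐ oxidative semipinacol contraction of ring B (6→5) of styrene 7.
3. 7 ⇐ ferruginol methyl ether 6 ⇐ enantioselective cationic bicyclisation of homogeranylarene 5 (rings A and B closed together onto the purchased arene ring C) ⇐ 1 + 3.
4. 21 ⇐ abietic acid 14: rings A/B with C4, C5, C9, C10 are bought; ring C is opened at C13=C14, C14 becomes the C17 methylene, C13 is excised, and the diene is built by two Wittig reactions.
5. Ring order: arene C → A+B (polyene cyclisation) → B contracted → quinone → bicyclo[3.2.1]octane ([5+2]); no ring is formed in the labdane half.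

## Route

Step 1
Reactants: 1 2-isopropylanisole
Product: 2 4-(chloromethyl)-2-isopropylanisole
Conditions: (CH2O)n, conc. HCl, AcOH, 50 °C
Reagents that add atoms: formaldehyde (C=O); hydrogen chloride (Cl)
Why: Blanc chloromethylation occurs para to the methoxy group, the most activated and least hindered position; no stereocentre.

Step 2
Reactants: 2 4-(chloromethyl)-2-isopropylanisole; 3 geranyl chloride
Product: 5 4-[(3E)-4,8-dimethylnona-3,7-dien-1-yl]-2-isopropylanisole, via benzylic Grignard reagent 4 (not isolated)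
Conditions: Mg, THF, 0 °C (slow addition); then 3, CuI (5 mol %), THF, 0 °C
Reagents that add atoms: none
Why: Copper-catalysed Grignard–allyl chloride coupling proceeds by SN2 at the primary allylic carbon, so the (E)-trisubstituted olefin of geranyl chloride is carried over unchanged.

Step 3
Reactants: 5 4-[(3E)-4,8-dimethylnona-3,7-dien-1-yl]-2-isopropylanisole
Product: 6 (+)-ferruginol methyl ether [(5S,10S)-12-methoxyabieta-8,11,13-triene]
Conditions: (R)-3,3′-dichloro-BINOL·SbCl5 (0.5 equiv), CH2Cl2, −78 °C
Reagents that add atoms: none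
Why: Proton-initiated cationic polyene bicyclisation with a chiral Lewis-acid-assisted Brønsted acid; the chair–chair antiperiplanar addition across the (E)-olefin gives the trans A/B fusion, the promoter selects the olefin face (5S,10S), and the arene closes para to the isopropyl group.

Step 4
Reactants: 6 (+)-ferruginol methyl ether
Product: 7 (5S,10S)-12-methoxyabieta-6,8,11,13-tetraene
Conditions: DDQ (1.2 equiv), 1,4-dioxane, 80 °C
Reagents that add atoms: none
Why: DDQ benzylic dehydrogenation; hydride abstraction at C7 is assisted by the para methoxy group and loss of H6 gives the styrene without touching C5 or C10.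

Step 5
Reactants: 7 (5S,10S)-12-methoxyabieta-6,8,11,13-tetraene
Product: 8 (5S,7R,10S)-12-methoxy-5(6→7)abeo-abieta-8,11,13-trien-6-al dimethyl acetal (6-5-6 skeleton; CH(OMe)2 on the new ring carbon, α, trans to C20)
Conditions: PhI(OH)OTs (1.2 equiv), MeOH/HC(OMe)3, 0 → 23 °C
Reagents that add atoms: methanol (CO)
Why: Iodine(III)-mediated oxidative ring contraction of a 1,2-dihydronaphthalene (semipinacol 1,2-aryl shift); the iodane adds to C6 from the α face (β face blocked by the axial C19/C20 methyls), its equatorial C–I bond is antiperiplanar to C7–C8, and aryl migration with MeOH capture at C7 delivers the acetal α.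

Step 6
Reactants: 8 ring-contracted methyl ether acetal
Product: 9 (5S,7R,10S)-12-hydroxy-5(6→7)abeo-abieta-8,11,13-trien-6-al dimethyl acetal
Conditions: NaSEt (4 equiv), DMF, 130 °C; then AcOH
Reagents that add atoms: none
Why: SN2 O-demethylation by thiolate leaves the base-stable acetal and all stereocentres untouched.

Step 7
Reactants: 9 phenol acetal
Product: 13 (5S,7R,10S)-12-hydroxy-11,14-dioxo-5(6→7)abeo-abieta-8,12-dien-6-al, via o-quinone acetal 10 (not isolated), via arylthio catechol acetal 11 (not isolated), via hydroxyquinone acetal 12 (not isolated)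
Conditions: IBX (1.2 equiv), CHCl3/MeOH, 23 °C; then C6F5SH; then NaOH, MeOH, O2 (1 atm); then 2 M HCl, THF, 23 °C
Reagents that add atoms: IBX (OI1(=O)OC(=O)c2ccccc12); sodium hydroxide ([Na+].[OH-]); water (O)
Why: One-pot IBX ortho-oxygenation of the phenol at C11, thiol conjugate addition at C14, aerobic re-oxidation with hydroxide ipso-substitution to the 12-hydroxy-11,14-quinone (sequence known for the closely related dichroanone), then acetal hydrolysis; C7 keeps the thermodynamically preferred α-formyl configuration.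

Step 8
Reactants: 14 (−)-abietic acid
Product: 15 13-oxo-13,14-secoabiet-7-en-14-al-18-oic acid
Conditions: O3 (1.0 equiv, Sudan Red end point), CH2Cl2/MeOH, −78 °C; then Me2S
Reagents that add atoms: ozone ([O-][O+]=O)
Why: Regioselective ozonolysis of the more accessible C13=C14 bond of the diene (the same bond that OsO4 and KMnO4 attack first); the enal formed is deactivated toward a second cleavage and C4, C5, C9, C10 are untouched.

Step 9
Reactants: 15 keto enal acid
Product: 17 13-oxo-13,14-secoabiet-8(14)-en-18-oic acid, via tosylhydrazone 16 (not isolated)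
Conditions: TsNHNH2 (1.05 equiv), THF, 23 °C; then catecholborane (3 equiv), CHCl3, 0 °C; then NaOAc·3H2O, 60 °C
Reagents that add atoms: none
Why: Kabalka reductive 1,3-transposition: the aldehyde condenses in preference to the hindered isopropyl ketone, and the allylic diazene loses N2 by retro-ene to place the new hydrogen on C7 and the double bond exocyclic (C8=CH2), with C9 untouched.

Step 10
Reactants: 17 exocyclic methylene keto acid
Product: 18 12-hydroxy-13-oxo-13,14-secoabiet-8(14)-en-18-oic acid (C12 epimers)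
Conditions: KHMDS (2.3 equiv), THF, −78 °C; then 2-(phenylsulfonyl)-3-phenyloxaziridine (1.3 equiv); then AcOH
Reagents that add atoms: 2-(phenylsulfonyl)-3-phenyloxaziridine (O=S(=O)(c1ccccc1)N1OC1c1ccccc1)
Why: Davis α-hydroxylation of the kinetic enolate formed on the CH2 side (C12) of the ketone in the carboxylate dianion; the new C12 centre is destroyed in the next step.

Step 11
Reactants: 18 α-hydroxy ketone acid
Product: 19 (4R,5R,9S,10R)-12-oxo-13,14,15,16-tetranorlabd-8(17)-en-18-oic acid
Conditions: NaIO4 (2 equiv), THF/H2O, 23 °C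
Reagents that add atoms: none
Why: Periodate (Malaprade-type) cleavage of the α-ketol breaks C12–C13 to give the C12 aldehyde and isobutyric acid under neutral conditions that spare the exocyclic olefin.

Step 12
Reactants: 19 C12 aldehyde acid
Product: 20 (12E)-14-oxo-15-norlabda-8(17),12-dien-18-oic acid
Conditions: Ph3P=C(CH3)CHO (2.5 equiv), PhMe, 90 °C
Reagents that add atoms: 2-(triphenylphosphoranylidene)propanal (CC(C=O)=P(c1ccccc1)(c1ccccc1)c1ccccc1)
Why: Wittig olefination with a stabilised ylide gives the (E)-trisubstituted enal (CHO trans to C11′) and tolerates the free acid.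

Step 13
Reactants: 20 (E)-enal acid
Product: 21 4-epi-trans-communic acid [(4R,5R,9S,10R)-labda-8(17),12E,14-trien-18-oic acid]
Conditions: Ph3PCH3Br (3.5 equiv), KOtBu (3.3 equiv), THF, 0 → 23 °C; aq. NH4Cl
Reagents that add atoms: methyltriphenylphosphonium bromide (C[P+](c1ccccc1)(c1ccccc1)c1ccccc1.[Br-])
Why: Wittig methylenation of the enal completes the 12E,14-diene; the first equivalent of ylide only deprotonates the acid and the 12E geometry is retained.

Step 14
Reactants: 13 hydroxyquinone aldehyde; 21 4-epi-trans-communic acid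
Product: 22 target [5+2] adduct (labdane half 4R,5R,9S,10R,12E,14R; quinoid half 5S,7R,8S,10S,13S)
Conditions: BF3·OEt2 (2.5 equiv), 21 (1.5 equiv), 4 Å MS, CH2Cl2, −78 → −20 °C
Reagents that add atoms: none
Why: Proposed new method: BF3 chelation of the C11 carbonyl/C12 hydroxyl turns 13 into the C8–C9–C11–C12–C13 oxidopentadienyl cation, the unsubstituted diene terminus C15′ attacks C13 (β-carbon of the chelated hydroxy-enone) on the α face anti to the C20 methyl, and the allyl cation closes at C14′ onto C8 on the same face in a compact endo ion pair, giving C8(S), C13(S), C14′(R) with the 12′E olefin retained and the diosphenol C12=O/C11–OH; the closest known reactions are the BF3-catalysed intramolecular perezone→pipitzol [5+2] and Büchi/Engler quinone–alkene [5+2] cycloadditions.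

## Compound list

1 | 2-isopropylanisole | COc1ccccc1C(C)C | starting material
2 | 4-(chloromethyl)-2-isopropylanisole | COc1ccc(CCl)cc1C(C)C | intermediate
3 | geranyl chloride | CC(C)=CCC/C(C)=C/CCl | starting material
4 | (3-isopropyl-4-methoxybenzyl)magnesium chloride | COc1ccc(C[Mg]Cl)cc1C(C)C | intermediate
5 | 4-[(3E)-4,8-dimethylnona-3,7-dien-1-yl]-2-isopropylanisole | COc1ccc(CC/C=C(\C)CCC=C(C)C)cc1C(C)C | intermediate
6 | (+)-ferruginol methyl ether | COc1cc2c(cc1C(C)C)CC[C@H]1C(C)(C)CCC[C@]21C | intermediate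
7 | 6,7-dehydroferruginol methyl ether | COc1cc2c(cc1C(C)C)C=C[C@H]1C(C)(C)CCC[C@]21C | intermediate
8 | ring-contracted 12-methoxy dimethyl acetal (7α) | COc1cc2c(cc1C(C)C)[C@H](C(OC)OC)[C@H]1C(C)(C)CCC[C@]21C | intermediate
9 | ring-contracted 12-phenol dimethyl acetal | Oc1cc2c(cc1C(C)C)[C@H](C(OC)OC)[C@H]1C(C)(C)CCC[C@]21C | intermediate
10 | 11,12-o-quinone acetal | O=C1C(=O)C2=C(C=C1C(C)C)[C@H](C(OC)OC)[C@H]1C(C)(C)CCC[C@]21C | intermediate
11 | 14-(pentafluorophenylthio)-11,12-catechol acetal | Oc1c(O)c2c(c(Sc3c(F)c(F)c(F)c(F)c3F)c1C(C)C)[C@H](C(OC)OC)[C@H]1C(C)(C)CCC[C@]21C | intermediate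
12 | 12-hydroxy-11,14-quinone acetal | CC(C)C1=C(O)C(=O)C2=C(C1=O)[C@H](C(OC)OC)[C@H]1C(C)(C)CCC[C@]21C | intermediate
13 | 12-hydroxy-11,14-quinone 7α-aldehyde (taiwaniaquinone A-type) | CC(C)C1=C(O)C(=O)C2=C(C1=O)[C@H](C=O)[C@H]1C(C)(C)CCC[C@]21C | intermediate
14 | (−)-abietic acid | CC(C)C1=CC2=CC[C@@H]3[C@](C)(CCC[C@@]3(C)C(=O)O)[C@H]2CC1 | starting material
15 | 13-oxo-13,14-secoabiet-7-en-14-al-18-oic acid | O=CC1=CC[C@@H]2[C@](C)(CCC[C@@]2(C)C(=O)O)[C@H]1CCC(=O)C(C)C | intermediate
16 | 14-tosylhydrazone of 15 | Cc1ccc(cc1)S(=O)(=O)NN=CC1=CC[C@@H]2[C@](C)(CCC[C@@]2(C)C(=O)O)[C@H]1CCC(=O)C(C)C | intermediate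
17 | 13-oxo-13,14-secoabiet-8(14)-en-18-oic acid | C=C1CC[C@@H]2[C@](C)(CCC[C@@]2(C)C(=O)O)[C@H]1CCC(=O)C(C)C | intermediate
18 | 12-hydroxy-13-oxo-13,14-secoabiet-8(14)-en-18-oic acid | C=C1CC[C@@H]2[C@](C)(CCC[C@@]2(C)C(=O)O)[C@H]1CC(O)C(=O)C(C)C | intermediate
19 | 12-oxo-13,14,15,16-tetranorlabd-8(17)-en-18-oic acid | C=C1CC[C@@H]2[C@](C)(CCC[C@@]2(C)C(=O)O)[C@H]1CC=O | intermediate
20 | (12E)-14-oxo-15-norlabda-8(17),12-dien-18-oic acid | C=C1CC[C@@H]2[C@](C)(CCC[C@@]2(C)C(=O)O)[C@H]1C/C=C(\C)C=O | intermediate
21 | 4-epi-trans-communic acid | C=C1CC[C@@H]2[C@](C)(CCC[C@@]2(C)C(=O)O)[C@H]1C/C=C(\C)C=C | intermediate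
22 | target (CNP0269191.1) | C=C1CC[C@@H]2[C@](C)(CCC[C@@]2(C)C(=O)O)[C@H]1C/C=C(\C)[C@H]1C[C@@]2(C(C)C)C(=O)C(O)=C3[C@@]1(C2=O)[C@H](C=O)[C@H]1C(C)(C)CCC[C@]31C | target

## Totals and risks

Total step count: 14. Longest linear sequence: 8 (steps 1–7, then 14); the labdane branch is steps 8–13.

Three steps most likely to fail:

**Step 14 (intermolecular [5+2]).** Diene 21 may cyclise or undergo Prins chemistry under BF3 before the first C–C bond forms. The fallback sets out from 13 and 21 and separates a neutral bond formation from the skeletal shift. Heating 13 and 21 with Er(fod)3 in toluene brings about a Lewis-acid-templated Diels–Alder reaction across the hydroxy-bearing C12=C13 bond, with 21 as the 4π partner (C15′ to C13, C12′ to C12, α face), giving the cis-fused [4+2] adduct F1. Treating F1 with TMSOTf or BF3·OEt2 at −40 °C ionises the C12–C12′ bond to the chelated enediolate/allyl cation pair, which recloses between C14′ and C8 (1,3-shift), and the route comes back at 22.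

**Step 5 (iodine(III) ring contraction).** The electron-rich arene may be attacked, or simple 6,7-dimethoxylation may win. The fallback sets out from 6 and uses a carbene-based contraction instead. CrO3/AcOH benzylic oxidation gives sugiol methyl ether F2. NaH/HCO2Et gives the 6-hydroxymethylene ketone F3. Deformylative diazo transfer (TsN3, Et3N) gives the 6-diazo-7-ketone F4. Photochemical Wolff rearrangement in MeOH, followed by NaOMe equilibration, gives the ring-contracted 7α-methyl ester F5. DIBAL-H at −78 °C gives the aldehyde F6, and HC(OMe)3/PPTS in MeOH brings the route back at 8.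

**Step 7 (one-pot phenol → hydroxyquinone aldehyde).** The o-quinone 10 can tautomerise to a C7=C8 quinone methide before the thiol adds. The fallback sets out from 8 and introduces the oxygens stepwise through a para-quinone oxidation. NBS brominates C11 (ortho to OMe) to give the 11-bromide F7. n-BuLi exchange, B(OMe)3 and then H2O2/NaOH give the 11-phenol F8, whose para position C14 is free. Fremy's salt (Teuber oxidation) gives the 12-methoxy-11,14-quinone acetal F9. Aqueous HClO4/THF hydrolyses both the vinylogous ester and the acetal, and the route comes back at 13.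

## Further compounds

F1 | step 14 | cis-fused Diels–Alder adduct of 13 and 21 across C12=C13 (12-OH and 13-iPr cis) | C=C1CC[C@@H]2[C@](C)(CCC[C@@]2(C)C(=O)O)[C@H]1C[C@H]1[C@@]2(O)C(=O)C3=C(C(=O)[C@@]2(C(C)C)CC=C1C)[C@H](C=O)[C@H]1C(C)(C)CCC[C@]31C
F2 | step 5 | sugiol methyl ether | COc1cc2c(cc1C(C)C)C(=O)C[C@H]1C(C)(C)CCC[C@]21C
F3 | step 5 | 6-(hydroxymethylene)sugiol methyl ether | COc1cc2c(cc1C(C)C)C(=O)C(=CO)[C@H]1C(C)(C)CCC[C@]21C
F4 | step 5 | 6-diazosugiol methyl ether | COc1cc2c(cc1C(C)C)C(=O)C(=[N+]=[N-])[C@H]1C(C)(C)CCC[C@]21C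
F5 | step 5 | ring-contracted 7α-methyl ester | COc1cc2c(cc1C(C)C)[C@H](C(=O)OC)[C@H]1C(C)(C)CCC[C@]21C
F6 | step 5 | ring-contracted 7α-aldehyde (12-methoxy) | COc1cc2c(cc1C(C)C)[C@H](C=O)[C@H]1C(C)(C)CCC[C@]21C
F7 | step 7 | 11-bromo-12-methoxy acetal | COc1c(Br)c2c(cc1C(C)C)[C@H](C(OC)OC)[C@H]1C(C)(C)CCC[C@]21C
F8 | step 7 | 11-hydroxy-12-methoxy acetal | COc1c(O)c2c(cc1C(C)C)[C@H](C(OC)OC)[C@H]1C(C)(C)CCC[C@]21C
F9 | step 7 | 12-methoxy-11,14-quinone acetal | CC(C)C1=C(OC)C(=O)C2=C(C1=O)[C@H](C(OC)OC)[C@H]1C(C)(C)CCC[C@]21C
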